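A direct plan would merge two pyranones, 5-acetyl-6-methyl-2H-pyran-2-one (A1) and methyl (4-methoxy-2-oxo-2H-pyran-6-yl)acetate (A2), in a carbanion-induced ring transformation to the coumarin A3, making rings A and B at once.
It would finish with a rhodium-catalysed asymmetric 1,4-addition of 4-hydroxyphenylboronic acid to A3.
Weakest would be the ring transformation: it has no precedent, needs attack at the fully substituted C6 of A1 and a Dieckmann closure beside a base-labile pyranone, so the whole core would hang on an untested closure.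
Next would be the final aryl addition: the only stereocentre would be set last, on the most precious material, at a C4 blocked by the peri methyl on C5 and deactivated by the 7-OH.
Third would be the mono-C-acylation of a pyranone dienolate to A2, where O-acylation and double acylation compete.

Plan of the new route
The route cuts ring B at C3–C4 and O1–C2: the unit O1–C8a–C4a–C4, with C4 benzylic, ortho to O1 and para to O7 on ring A, is a latent ortho-quinone methide that takes up an acetate equivalent under a chiral squaramide (formal [4+2]).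
Ring D is cut at its pyranone C4–C5 and O1–C2 bonds (a malonyl unit on a C6 acetyl group), and the bond from C4 to ring C is a Grignard bond.
Ring A is bought as 2,4-dihydroxy-6-methylbenzaldehyde, whose CHO (future C4) already lies between OH and CH3.
Rings arise in the order A (bought), B together with C4 (step 4), D (step 6).
No ring transformation and no pyranone dienolate occur; the stereocentre is set early, on cheap material, by a small nucleophile adding to a planar C4, where the C5 methyl group fixes the quinone methide geometry instead of blocking an acceptor.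

Key step: step 4

Remark on the chemistry: the squaramide is used as the pseudo-enantiomer that delivers the (4R) sense of addition to quinone methide 8.

Step 1
Reactants: 1 2,4-dihydroxy-6-methylbenzaldehyde
Product: 2 3-bromo-4,6-dihydroxy-2-methylbenzaldehyde
Conditions: NBS (1.0 equiv), MeCN, –20 → 0 °C
Reagents that add atoms: N-bromosuccinimide, O=C1CCC(=O)N1Br
Why: Electrophilic aromatic bromination should go to the one ring position that is para to a hydroxyl group (the chelated 2-OH) and ortho to the other, next to the methyl group, by analogy with the known chlorination of this aldehyde at the same carbon; this carbon is the future C6 of ring A, so the substitution pattern is fixed here and no stereocentre is formed.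

Step 2
Reactants: 2 3-bromo-4,6-dihydroxy-2-methylbenzaldehyde
Product: 3 4-(benzyloxy)-3-bromo-6-hydroxy-2-methylbenzaldehyde
Conditions: BnBr (1.05 equiv), K2CO3 (1.0 equiv), acetone, 40 °C
Reagents that add atoms: benzyl bromide, BrCc1ccccc1
Why: Williamson etherification with one equivalent of base should alkylate only the more acidic 4-OH (future O7), since the 6-OH (future O1) is held in a hydrogen bond to the aldehyde; no stereocentre is formed.

Step 3
Reactants: 3 4-(benzyloxy)-3-bromo-6-hydroxy-2-methylbenzaldehyde; 4 4-(benzyloxy)phenylmagnesium bromide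
Product: 6 5-(benzyloxy)-2-{[4-(benzyloxy)phenyl](4-methylbenzenesulfonyl)methyl}-4-bromo-3-methylphenol (racemic), via benzhydrol 5 (not isolated)
Conditions: 4 (2.3 equiv), THF, –20 → 0 °C; then TolSO2Na (3 equiv), HCO2H–H2O, 0 → 20 °C
Reagents that add atoms: sodium 4-methylbenzenesulfinate, Cc1ccc(cc1)S(=O)[O-].[Na+]
Why: Grignard 1,2-addition to the aldehyde (the first equivalent is consumed by the phenol) gives the benzhydrol 5, which on acidification ionises at the doubly donor-stabilised C4 and is captured by the soft sulfinate sulfur (SN1-type substitution) to give the bench-stable quinone methide precursor 6; C4 is racemic here by design, because step 4 passes through a planar intermediate.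

Step 4
Reactants: 6 5-(benzyloxy)-2-{[4-(benzyloxy)phenyl](4-methylbenzenesulfonyl)methyl}-4-bromo-3-methylphenol (racemic); 7 2,2-dimethyl-1,3-dioxane-4,6-dione (Meldrum's acid)
Product: 11 (4R)-7-(benzyloxy)-4-[4-(benzyloxy)phenyl]-6-bromo-5-methyl-3,4-dihydro-2H-chromen-2-one, via ortho-quinone methide 8 (not isolated), via Meldrum's acid adduct 9 (not isolated), via lactone carboxylic acid 10 (not isolated)
Conditions: 7 (1.5 equiv), quinidine- or quinine-derived 9-epi squaramide 3-{[3,5-bis(trifluoromethyl)phenyl]amino}-4-[(6′-methoxycinchonan-9-yl)amino]cyclobut-3-ene-1,2-dione (10 mol %, pseudo-enantiomer chosen for the configuration of 11), 5% aq. NaHCO3, CH2Cl2, 0 °C; then p-TsOH·H2O (0.2 equiv), toluene, 90 °C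
Reagents that add atoms: none
Why: Bicarbonate deprotonates the C8a phenol of 6, 1,4-elimination of sulfinate gives the ortho-quinone methide 8 (O1=C8a–C4a=C4), and the squaramide binds the quinone methide oxygen by two N–H bonds while its protonated quinuclidine holds the Meldrum's acid anion, which adds to C4 (1,4-addition that restores the aromaticity of ring A) to give 9; acid then lets the C8a phenol attack a Meldrum's carbonyl with loss of acetone (10), and decarboxylation gives 11. The closest known reaction type is the bifunctional-squaramide-catalysed addition of Meldrum's acid to ortho-quinone methides generated in situ from 2-(1-sulfonylalkyl)phenols, which gives 4-aryl-3,4-dihydrocoumarins after lactonisation and decarboxylation. Ring B closes by 6-exo-trig lactonisation at O1–C2 after the C3–C4 bond has been made, so the step is a formal [4+2] of the quinone methide with a ketene equivalent. The C4 stereocentre is set by the catalyst, which should shield one face of the planar C4 of 8. The step needs one quinone methide geometry and one lactonising oxygen: allylic 1,3-strain with the C5 methyl group should force the aryl group on C4 to the side of the carbonyl oxygen, and only the C8a oxygen is free because O7 is benzylated. The nucleophile is small and C4 is planar, so the peri methyl group that would block a coumarin acceptor should not hinder bond formation here.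

Step 5
Reactants: 11 (4R)-7-(benzyloxy)-4-[4-(benzyloxy)phenyl]-6-bromo-5-methyl-3,4-dihydro-2H-chromen-2-one; 12 tributyl(1-ethoxyethenyl)stannane
Product: 14 (4R)-6-acetyl-7-(benzyloxy)-4-[4-(benzyloxy)phenyl]-5-methyl-3,4-dihydro-2H-chromen-2-one, via enol ether 13 (not isolated)
Conditions: Pd(P(t-Bu)3)2 (5 mol %), CsF (2.2 equiv), dioxane, 90 °C; then 1 M HCl, THF, 20 °C
Reagents that add atoms: water, O
Why: Stille coupling, in which oxidative addition of the di-ortho-substituted C6–Br bond to zerovalent palladium is helped by the bulky electron-rich phosphine and transmetalation of the small alkoxyvinyl group by fluoride, followed by acid hydrolysis of enol ether 13 to the methyl ketone; the conditions are neutral to weakly acidic, so lactone ring B and C4 should be untouched.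

Step 6
Reactants: 14 (4R)-6-acetyl-7-(benzyloxy)-4-[4-(benzyloxy)phenyl]-5-methyl-3,4-dihydro-2H-chromen-2-one; 15 malonyl dichloride (propanedioyl dichloride)
Product: 17 (4R)-7-(benzyloxy)-4-[4-(benzyloxy)phenyl]-6-(4-hydroxy-2-oxo-2H-pyran-6-yl)-5-methyl-3,4-dihydro-2H-chromen-2-one, via silyl enol ether 16 (not isolated)
Conditions: Me3SiOTf (1.2 equiv), Et3N (1.5 equiv), CH2Cl2, 0 °C; pentane extraction; then 15 (1.1 equiv), Et2O, –78 → 20 °C; filtration of the product
Reagents that add atoms: none
Why: Soft enolisation silylates the aryl methyl ketone, which is more acidic than the lactone, and the enol ether 16 is then C-acylated at its terminal carbon by malonyl dichloride (pyranone C4–C5 bond) and closes through the ketone-derived oxygen on the second acyl chloride (pyranone O1–C2 bond), the known double acylation of silyl enol ethers that gives 4-hydroxy-2-pyranones; no base is present, so ring B and C4 should survive.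

Step 7
Reactants: 17 (4R)-7-(benzyloxy)-4-[4-(benzyloxy)phenyl]-6-(4-hydroxy-2-oxo-2H-pyran-6-yl)-5-methyl-3,4-dihydro-2H-chromen-2-one
Product: 18 (4R)-7-(benzyloxy)-4-[4-(benzyloxy)phenyl]-6-(4-methoxy-2-oxo-2H-pyran-6-yl)-5-methyl-3,4-dihydro-2H-chromen-2-one
Conditions: Me2SO4 (1.2 equiv), K2CO3 (1.5 equiv), acetone, 40 °C
Reagents that add atoms: dimethyl sulfate, COS(=O)(=O)OC
Why: O-Alkylation of the vinylogous carboxylic acid (pKa about 5) with dimethyl sulfate and carbonate should give the 4-methoxy-2-pyranone, the usual site of methylation of 4-hydroxy-2-pyranones under these conditions, and no other oxygen competes because both phenols are benzylated; C4 is not acidic and is not affected.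

Step 8
Reactants: 18 (4R)-7-(benzyloxy)-4-[4-(benzyloxy)phenyl]-6-(4-methoxy-2-oxo-2H-pyran-6-yl)-5-methyl-3,4-dihydro-2H-chromen-2-one
Product: 19 (4R)-7-hydroxy-4-(4-hydroxyphenyl)-6-(4-methoxy-2-oxo-2H-pyran-6-yl)-5-methyl-3,4-dihydro-2H-chromen-2-one
Conditions: BCl3 (6 equiv), C6HMe5 (6 equiv), CH2Cl2, –78 °C; then H2O, –78 → 0 °C
Reagents that add atoms: none
Why: Lewis acid cleavage of the two aryl benzyl ethers at low temperature with pentamethylbenzene as a non-basic scavenger of the benzyl cation should spare the vinylogous methyl ester, the pyranone double bonds (which hydrogenolysis would endanger) and the lactone, and does not touch C4.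

Compound list
1 | 2,4-dihydroxy-6-methylbenzaldehyde | Cc1cc(O)cc(O)c1C=O | starting material
2 | 3-bromo-4,6-dihydroxy-2-methylbenzaldehyde | Cc1c(Br)c(O)cc(O)c1C=O | intermediate
3 | 4-(benzyloxy)-3-bromo-6-hydroxy-2-methylbenzaldehyde | Cc1c(Br)c(OCc2ccccc2)cc(O)c1C=O | intermediate
4 | 4-(benzyloxy)phenylmagnesium bromide | Br[Mg]c1ccc(OCc2ccccc2)cc1 | starting material
5 | 5-(benzyloxy)-2-{[4-(benzyloxy)phenyl](hydroxy)methyl}-4-bromo-3-methylphenol (racemic, not isolated) | Cc1c(Br)c(OCc2ccccc2)cc(O)c1C(O)c1ccc(OCc2ccccc2)cc1 | intermediate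
6 | 5-(benzyloxy)-2-{[4-(benzyloxy)phenyl](4-methylbenzenesulfonyl)methyl}-4-bromo-3-methylphenol (racemic) | Cc1c(Br)c(OCc2ccccc2)cc(O)c1C(c1ccc(OCc2ccccc2)cc1)S(=O)(=O)c1ccc(C)cc1 | intermediate
7 | 2,2-dimethyl-1,3-dioxane-4,6-dione (Meldrum's acid) | CC1(C)OC(=O)CC(=O)O1 | starting material
8 | 3-(benzyloxy)-6-{[4-(benzyloxy)phenyl]methylidene}-4-bromo-5-methylcyclohexa-2,4-dien-1-one (ortho-quinone methide, not isolated) | O=C1C=C(OCc2ccccc2)C(Br)=C(C)C1=Cc1ccc(OCc2ccccc2)cc1 | intermediate
9 | 5-{(R)-[4-(benzyloxy)-3-bromo-6-hydroxy-2-methylphenyl][4-(benzyloxy)phenyl]methyl}-2,2-dimethyl-1,3-dioxane-4,6-dione (not isolated) | Cc1c(Br)c(OCc2ccccc2)cc(O)c1[C@@H](c1ccc(OCc2ccccc2)cc1)C1C(=O)OC(C)(C)OC1=O | intermediate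
10 | (4R)-7-(benzyloxy)-4-[4-(benzyloxy)phenyl]-6-bromo-5-methyl-2-oxo-3,4-dihydro-2H-chromene-3-carboxylic acid (C3 epimers, not isolated) | Brc1c(OCc2ccccc2)cc2c(c1C)[C@@H](c1ccc(OCc3ccccc3)cc1)C(C(O)=O)C(=O)O2 | intermediate
11 | (4R)-7-(benzyloxy)-4-[4-(benzyloxy)phenyl]-6-bromo-5-methyl-3,4-dihydro-2H-chromen-2-one | Brc1c(OCc2ccccc2)cc2c(c1C)[C@@H](c1ccc(OCc3ccccc3)cc1)CC(=O)O2 | intermediate
12 | tributyl(1-ethoxyethenyl)stannane | CCCC[Sn](CCCC)(CCCC)C(=C)OCC | starting material
13 | (4R)-7-(benzyloxy)-4-[4-(benzyloxy)phenyl]-6-(1-ethoxyethenyl)-5-methyl-3,4-dihydro-2H-chromen-2-one (not isolated) | CCOC(=C)c1c(OCc2ccccc2)cc2c(c1C)[C@@H](c1ccc(OCc3ccccc3)cc1)CC(=O)O2 | intermediate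
14 | (4R)-6-acetyl-7-(benzyloxy)-4-[4-(benzyloxy)phenyl]-5-methyl-3,4-dihydro-2H-chromen-2-one | CC(=O)c1c(OCc2ccccc2)cc2c(c1C)[C@@H](c1ccc(OCc3ccccc3)cc1)CC(=O)O2 | intermediate
15 | malonyl dichloride (propanedioyl dichloride) | O=C(Cl)CC(Cl)=O | starting material
16 | (4R)-7-(benzyloxy)-4-[4-(benzyloxy)phenyl]-5-methyl-6-{1-[(trimethylsilyl)oxy]ethenyl}-3,4-dihydro-2H-chromen-2-one (not isolated) | C=C(O[Si](C)(C)C)c1c(OCc2ccccc2)cc2c(c1C)[C@@H](c1ccc(OCc3ccccc3)cc1)CC(=O)O2 | intermediate
17 | (4R)-7-(benzyloxy)-4-[4-(benzyloxy)phenyl]-6-(4-hydroxy-2-oxo-2H-pyran-6-yl)-5-methyl-3,4-dihydro-2H-chromen-2-one | Oc1cc(-c2c(OCc4ccccc4)cc3c(c2C)[C@@H](c2ccc(OCc4ccccc4)cc2)CC(=O)O3)oc(=O)c1 | intermediate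
18 | (4R)-7-(benzyloxy)-4-[4-(benzyloxy)phenyl]-6-(4-methoxy-2-oxo-2H-pyran-6-yl)-5-methyl-3,4-dihydro-2H-chromen-2-one | COc1cc(-c2c(OCc4ccccc4)cc3c(c2C)[C@@H](c2ccc(OCc4ccccc4)cc2)CC(=O)O3)oc(=O)c1 | intermediate
19 | (4R)-7-hydroxy-4-(4-hydroxyphenyl)-6-(4-methoxy-2-oxo-2H-pyran-6-yl)-5-methyl-3,4-dihydro-2H-chromen-2-one | COc1cc(-c2c(O)cc3c(c2C)[C@@H](c2ccc(O)cc2)CC(=O)O3)oc(=O)c1 | target

Total step count: 8
Longest linear sequence: 8 steps (1 → 19); all other reactants are commercial.

Steps most likely to fail

Step 4. The planar quinone methide 8 may be discriminated poorly by the catalyst, since its aryl group should lie syn to the carbonyl oxygen, unlike the usual substrates. The ee may also erode by reversible loss of the Meldrum's acid anion from adduct 9 before the lactone closes. Fallback: setting out from 6, the same annulation run with an achiral phase-transfer catalyst (Bu4NBr, aq. NaHCO3, CH2Cl2; then p-TsOH, toluene, 90 °C) would give racemic 7-(benzyloxy)-4-[4-(benzyloxy)phenyl]-6-bromo-5-methyl-3,4-dihydro-2H-chromen-2-one F1. Resolution by preparative chromatography on a chiral stationary phase would deliver the (4R)-enantiomer, which is 11.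

Step 5. Oxidative addition and transmetalation may be slow at the bromide flanked by OBn and CH3, so that protodebromination or homocoupling of the stannane takes over. Fallback: setting out from 11, Sonogashira coupling with ethynyltrimethylsilane (PdCl2(PPh3)2, CuI, i-Pr2NH, DMF, 80 °C), in which the linear alkyne is the least hindered carbon nucleophile, would give (4R)-7-(benzyloxy)-4-[4-(benzyloxy)phenyl]-5-methyl-6-[(trimethylsilyl)ethynyl]-3,4-dihydro-2H-chromen-2-one F2. Gold-catalysed Markovnikov hydration with protodesilylation (AuCl(PPh3)/AgOTf, H2O, dioxane, 70 °C) would then return to the route at ketone 14.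

Step 6. The lactone enol may be silylated and acylated in competition, 16 may be O-acylated, or malonyl dichloride may oligomerise through chlorocarbonylketene. Fallback: setting out from 14 (through 16), ZnCl2-promoted C-acylation with methyl 3-chloro-3-oxopropanoate would give methyl 5-{(4R)-7-(benzyloxy)-4-[4-(benzyloxy)phenyl]-5-methyl-2-oxo-3,4-dihydro-2H-chromen-6-yl}-3,5-dioxopentanoate F3. Separate lactonisation (DBU 0.2 equiv, toluene, 80 °C, loss of methanol) would return to the route at 17.

Further compounds
F1 | step 4 | rac-7-(benzyloxy)-4-[4-(benzyloxy)phenyl]-6-bromo-5-methyl-3,4-dihydro-2H-chromen-2-one | Brc1c(OCc2ccccc2)cc2c(c1C)C(c1ccc(OCc3ccccc3)cc1)CC(=O)O2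
F2 | step 5 | (4R)-7-(benzyloxy)-4-[4-(benzyloxy)phenyl]-5-methyl-6-[(trimethylsilyl)ethynyl]-3,4-dihydro-2H-chromen-2-one | C[Si](C)(C)C#Cc1c(OCc2ccccc2)cc2c(c1C)[C@@H](c1ccc(OCc3ccccc3)cc1)CC(=O)O2
F3 | step 6 | methyl 5-{(4R)-7-(benzyloxy)-4-[4-(benzyloxy)phenyl]-5-methyl-2-oxo-3,4-dihydro-2H-chromen-6-yl}-3,5-dioxopentanoate | COC(=O)CC(=O)CC(=O)c1c(OCc2ccccc2)cc2c(c1C)[C@@H](c1ccc(OCc3ccccc3)cc1)CC(=O)O2
A1 | direct plan | 5-acetyl-6-methyl-2H-pyran-2-one | CC(=O)C1=C(C)OC(=O)C=C1
A2 | direct plan | methyl (4-methoxy-2-oxo-2H-pyran-6-yl)acetate | COC(=O)CC1=CC(OC)=CC(=O)O1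
A3 | direct plan | 7-hydroxy-6-(4-methoxy-2-oxo-2H-pyran-6-yl)-5-methyl-2H-chromen-2-one | COc1cc(-c2c(O)cc3c(c2C)C=CC(=O)O3)oc(=O)c1
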